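Ring A of the target carries four different substituents in a fixed sequence (O1 on C8a, prenyl on C8, OMe on C7, O on C5; flavanone numbering). The route builds this ring from a four-membered ring and an alkyne, so no regiochemical choice on a preformed arene is needed. Heating 3-ethoxycyclobutenone with a prenylated methoxyalkyne gives, in one operation, a vinylketene, its [2+2] adduct and then the benzene ring. C8–C8a and C6–C7 are made, C4a–C8a closes, and the only free phenol is the future O1 with C4a as its only open ortho carbon. Formylation, chalcone assembly, asymmetric epoxidation and 6-endo ring closure then set C2 and C3; the C5 ethyl ether is cleaved last.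

Key step: step 2

Remark: the C5 oxygen is kept as its ethyl ether until ring C is closed, because a second free phenol beside the ketone would compete with O1 in that ring closure.

Step 1
Reactants: 1 chloroacetaldehyde dimethyl acetal (2-chloro-1,1-dimethoxyethane); 2 prenyl bromide (1-bromo-3-methylbut-2-ene)
Product: 4 1-methoxy-5-methylhex-4-en-1-yne, via lithium methoxyacetylide 3 (not isolated)
Conditions: n-BuLi, Et2NH (3.0 equiv each), THF, 0 °C; 1, 0 °C → rt; then 2, HMPA, −78 °C → rt
Reagents that add atoms: none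
Why: Twofold base-induced elimination (MeOH, then HCl) and deprotonation convert the chloroacetal into the lithium alkoxyacetylide, and SN2 alkylation of this acetylide at the primary carbon of the allylic bromide in THF/HMPA is the standard entry to 1-methoxy-1-alkynes, the amide being used up so that none is left to isomerise the skipped enyne.

Step 2
Reactants: 5 3-ethoxycyclobut-2-en-1-one; 4 1-methoxy-5-methylhex-4-en-1-yne
Product: 10 5-ethoxy-3-methoxy-2-(3-methylbut-2-enyl)phenol, via vinylketene 6 (not isolated), via vinylcyclobutenone 7 (not isolated), via dienylketene 8 (not isolated), via cyclohexadienone 9 (not isolated)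
Conditions: 4 (1.5 equiv), toluene, 80 → 110 °C, sealed tube
Reagents that add atoms: none
Why: Thermal 4π electrocyclic opening of 5 should give vinylketene 6, which adds ynol ether 4 in a regioselective [2+2] cycloaddition to give cyclobutenone 7; a second 4π opening gives dienylketene 8, whose 6π electrocyclisation gives dienone 9, and tautomerisation gives phenol 10. This is a Danheiser benzannulation of a cyclobutenone with an alkoxyalkyne, the established route to resorcinol monoethers. Ring A is closed by the 6π electrocyclisation (C8a–C4a) after the cycloaddition has made C8–C8a and C6–C7. No stereocentre is created, since the centre of racemic 7 is lost on ring opening. The one selectivity needed is the orientation of the [2+2] step: the polarised ynol ether bonds through its nucleophilic, prenyl-bearing carbon to the ketene carbonyl carbon, so prenyl ends ortho and OMe meta to the new OH, while the ethoxy carbon becomes C5. A methyl ynol ether cannot lose an alkene by retro-ene fragmentation at these temperatures, and the excess of 4 keeps the ketene from acylating the product.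

Step 3
Reactants: 10 5-ethoxy-3-methoxy-2-(3-methylbut-2-enyl)phenol
Product: 12 6-ethoxy-2-hydroxy-4-methoxy-3-(3-methylbut-2-enyl)benzaldehyde, via hydroxymethylphenol 11 (not isolated)
Conditions: MgCl2, Et3N, (CH2O)n, MeCN, reflux
Reagents that add atoms: paraformaldehyde (reacts as formaldehyde), C=O
Why: In this magnesium-mediated ortho-formylation (Casnati–Skattebøl) the magnesium phenoxide delivers formaldehyde through a six-membered chelate to the only free ortho carbon (C4a), and a second formaldehyde oxidises the benzylic alkoxide by hydride transfer, so the para carbon between the two ethers is not attacked.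

Step 4
Reactants: 12 6-ethoxy-2-hydroxy-4-methoxy-3-(3-methylbut-2-enyl)benzaldehyde
Product: 13 6-ethoxy-4-methoxy-2-(methoxymethoxy)-3-(3-methylbut-2-enyl)benzaldehyde
Conditions: NaH, MOMCl, DMF, 0 °C → rt
Reagents that add atoms: chloromethyl methyl ether (MOMCl), COCCl
Why: Williamson-type O-alkylation of the sodium phenoxide masks the future O1 as an acetal that survives Grignard reagent, base and peroxide and is removed by acid.

Step 5
Reactants: 13 6-ethoxy-4-methoxy-2-(methoxymethoxy)-3-(3-methylbut-2-enyl)benzaldehyde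
Product: 14 1-[6-ethoxy-4-methoxy-2-(methoxymethoxy)-3-(3-methylbut-2-enyl)phenyl]ethan-1-ol (racemic)
Conditions: MeMgBr, THF, 0 °C; aq. NH4Cl
Reagents that add atoms: methylmagnesium bromide, C[Mg]Br
Why: Grignard 1,2-addition to the aldehyde gives the secondary benzylic alcohol, whose configuration does not matter because the centre is oxidised in the next step.

Step 6
Reactants: 14 1-[6-ethoxy-4-methoxy-2-(methoxymethoxy)-3-(3-methylbut-2-enyl)phenyl]ethan-1-ol
Product: 15 1-[6-ethoxy-4-methoxy-2-(methoxymethoxy)-3-(3-methylbut-2-enyl)phenyl]ethan-1-one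
Conditions: Dess–Martin periodinane, pyridine, CH2Cl2, 0 °C → rt
Reagents that add atoms: none
Why: Dess–Martin oxidation converts the secondary benzylic alcohol into the methyl ketone under buffered conditions that leave the MOM acetal, the prenyl double bond and the electron-rich ring untouched.

Step 7
Reactants: 16 isovanillin (3-hydroxy-4-methoxybenzaldehyde)
Product: 17 4-methoxy-3-(methoxymethoxy)benzaldehyde
Conditions: NaH, MOMCl, THF/DMF, 0 °C → rt
Reagents that add atoms: chloromethyl methyl ether (MOMCl), COCCl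
Why: Williamson-type O-alkylation protects the ring B hydroxyl, so that no phenoxide is present in the aldol and epoxidation steps and both acetals can later be removed together.

Step 8
Reactants: 15 1-[6-ethoxy-4-methoxy-2-(methoxymethoxy)-3-(3-methylbut-2-enyl)phenyl]ethan-1-one; 17 4-methoxy-3-(methoxymethoxy)benzaldehyde
Product: 19 (2E)-1-[6-ethoxy-4-methoxy-2-(methoxymethoxy)-3-(3-methylbut-2-enyl)phenyl]-3-[4-methoxy-3-(methoxymethoxy)phenyl]prop-2-en-1-one, via aldol adduct 18 (not isolated)
Conditions: KOH, EtOH, rt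
Reagents that add atoms: none
Why: In this Claisen–Schmidt condensation the ketone enolate adds to the non-enolisable aldehyde and the aldol adduct loses water by E1cB to give the conjugated (E)-enone.

Step 9
Reactants: 19 the (E)-chalcone
Product: 20 [6-ethoxy-4-methoxy-2-(methoxymethoxy)-3-(3-methylbut-2-enyl)phenyl]{(2R,3S)-3-[4-methoxy-3-(methoxymethoxy)phenyl]oxiran-2-yl}methanone
Conditions: poly-L-leucine, urea–H2O2, DBU, THF, rt
Reagents that add atoms: hydrogen peroxide (from its urea adduct), OO
Why: In this Juliá–Colonna epoxidation the hydroperoxide anion adds to the enone bound to the helical poly-L-leucine, which should expose the face leading to the (2R,3S)-trans-epoxide and so set the future C3 as R, while the electron-rich prenyl double bond is inert to the nucleophilic oxidant.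

Step 10
Reactants: 20 the (2R,3S)-epoxy ketone
Product: 22 (2R,3R)-5-ethoxy-3-hydroxy-2-(3-hydroxy-4-methoxyphenyl)-7-methoxy-8-(3-methylbut-2-enyl)-2,3-dihydro-4H-chromen-4-one, via diphenol epoxide 21 (not isolated)
Conditions: HCl (3 M in MeOH), THF, 40 °C
Reagents that add atoms: none
Why: Acidic methanolysis removes both MOM acetals, and the freed C8a hydroxyl opens the protonated epoxide at the benzylic carbon in a 6-endo mode with inversion, so C2 becomes R and trans to the retained C3–OH; the C5 oxygen cannot compete because it is still an ethyl ether.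

Step 11
Reactants: 22 the (2R,3R)-5-ethoxy dihydroflavonol
Product: 23 (2R,3R)-3,5-dihydroxy-2-(3-hydroxy-4-methoxyphenyl)-7-methoxy-8-(3-methylbut-2-enyl)-2,3-dihydro-4H-chromen-4-one (target)
Conditions: MgI2·OEt2, THF, 60 °C; aq. NH4Cl
Reagents that add atoms: none
Why: In this chelation-assisted ether cleavage the magnesium ion bridges the C4 carbonyl and the C5 ether oxygen and iodide removes the ethyl group by SN2, so the unchelated methyl ethers at C7 and C4' stay; the reagent is known to spare a C8 prenyl group in 5-alkoxyflavanones.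

Compound list
1 | 2-chloro-1,1-dimethoxyethane (chloroacetaldehyde dimethyl acetal) | COC(CCl)OC | starting material
2 | 1-bromo-3-methylbut-2-ene (prenyl bromide) | CC(C)=CCBr | starting material
3 | lithium methoxyacetylide (not isolated) | [Li]C#COC | intermediate
4 | 1-methoxy-5-methylhex-4-en-1-yne | COC#CCC=C(C)C | intermediate
5 | 3-ethoxycyclobut-2-en-1-one | CCOC1=CC(=O)C1 | starting material
6 | 3-ethoxybuta-1,3-dien-1-one, the vinylketene (not isolated) | C=C(OCC)C=C=O | intermediate
7 | 4-(1-ethoxyethenyl)-3-methoxy-2-(3-methylbut-2-enyl)cyclobut-2-en-1-one, racemic (not isolated) | CCOC(=C)C1C(=O)C(CC=C(C)C)=C1OC | intermediate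
8 | (3E)-5-ethoxy-3-methoxy-2-(3-methylbut-2-enyl)hexa-1,3,5-trien-1-one, the dienylketene (not isolated) | O=C=C(CC=C(C)C)/C(OC)=C\C(=C)OCC | intermediate
9 | 5-ethoxy-3-methoxy-2-(3-methylbut-2-enyl)cyclohexa-2,4-dien-1-one (not isolated) | O=C1CC(OCC)=CC(OC)=C1CC=C(C)C | intermediate
10 | 5-ethoxy-3-methoxy-2-(3-methylbut-2-enyl)phenol | CCOc1cc(O)c(CC=C(C)C)c(OC)c1 | intermediate
11 | 3-ethoxy-2-(hydroxymethyl)-5-methoxy-6-(3-methylbut-2-enyl)phenol (not isolated) | CCOc1cc(OC)c(CC=C(C)C)c(O)c1CO | intermediate
12 | 6-ethoxy-2-hydroxy-4-methoxy-3-(3-methylbut-2-enyl)benzaldehyde | CCOc1cc(OC)c(CC=C(C)C)c(O)c1C=O | intermediate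
13 | 6-ethoxy-4-methoxy-2-(methoxymethoxy)-3-(3-methylbut-2-enyl)benzaldehyde | CCOc1cc(OC)c(CC=C(C)C)c(OCOC)c1C=O | intermediate
14 | 1-[6-ethoxy-4-methoxy-2-(methoxymethoxy)-3-(3-methylbut-2-enyl)phenyl]ethan-1-ol, racemic | CCOc1cc(OC)c(CC=C(C)C)c(OCOC)c1C(C)O | intermediate
15 | 1-[6-ethoxy-4-methoxy-2-(methoxymethoxy)-3-(3-methylbut-2-enyl)phenyl]ethan-1-one | CCOc1cc(OC)c(CC=C(C)C)c(OCOC)c1C(C)=O | intermediate
16 | isovanillin (3-hydroxy-4-methoxybenzaldehyde) | COc1ccc(C=O)cc1O | starting material
17 | 4-methoxy-3-(methoxymethoxy)benzaldehyde | COCOc1cc(C=O)ccc1OC | intermediate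
18 | 1-[6-ethoxy-4-methoxy-2-(methoxymethoxy)-3-(3-methylbut-2-enyl)phenyl]-3-hydroxy-3-[4-methoxy-3-(methoxymethoxy)phenyl]propan-1-one, racemic aldol adduct (not isolated) | CCOc1cc(OC)c(CC=C(C)C)c(OCOC)c1C(=O)CC(O)c2ccc(OC)c(OCOC)c2 | intermediate
19 | (2E)-1-[6-ethoxy-4-methoxy-2-(methoxymethoxy)-3-(3-methylbut-2-enyl)phenyl]-3-[4-methoxy-3-(methoxymethoxy)phenyl]prop-2-en-1-one | CCOc1cc(OC)c(CC=C(C)C)c(OCOC)c1C(=O)/C=C/c2ccc(OC)c(OCOC)c2 | intermediate
20 | [6-ethoxy-4-methoxy-2-(methoxymethoxy)-3-(3-methylbut-2-enyl)phenyl]{(2R,3S)-3-[4-methoxy-3-(methoxymethoxy)phenyl]oxiran-2-yl}methanone | CCOc1cc(OC)c(CC=C(C)C)c(OCOC)c1C(=O)[C@@H]2O[C@H]2c3ccc(OC)c(OCOC)c3 | intermediate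
21 | [6-ethoxy-2-hydroxy-4-methoxy-3-(3-methylbut-2-enyl)phenyl][(2R,3S)-3-(3-hydroxy-4-methoxyphenyl)oxiran-2-yl]methanone (not isolated) | CCOc1cc(OC)c(CC=C(C)C)c(O)c1C(=O)[C@@H]2O[C@H]2c3ccc(OC)c(O)c3 | intermediate
22 | (2R,3R)-5-ethoxy-3-hydroxy-2-(3-hydroxy-4-methoxyphenyl)-7-methoxy-8-(3-methylbut-2-enyl)-2,3-dihydro-4H-chromen-4-one | COc1ccc([C@H]2Oc3c(CC=C(C)C)c(OC)cc(OCC)c3C(=O)[C@@H]2O)cc1O | intermediate
23 | (2R,3R)-3,5-dihydroxy-2-(3-hydroxy-4-methoxyphenyl)-7-methoxy-8-(3-methylbut-2-enyl)-2,3-dihydro-4H-chromen-4-one | COc1ccc([C@H]2Oc3c(CC=C(C)C)c(OC)cc(O)c3C(=O)[C@@H]2O)cc1O | target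

Total step count: 11. Longest linear sequence: 10 steps (steps 1 to 6 and 8 to 11); step 7 is a one-step side branch.

Steps most likely to fail

Step 2. The alkoxy group stabilises the cyclobutenone, so its ring opening may be slow, and the vinylketene may then be lost to self-condensation or to O-acylation of the product phenol before the ynol ether traps it. A basic methanol wash (K2CO3, MeOH) would return O-acylated phenol. The fallback functionalises a preformed phloroglucinol ring instead of building the ring; it sets out from prenyl bromide 2 and comes back to the route at ketone 15. Purchased 1-(2,6-dihydroxy-4-methoxyphenyl)ethan-1-one F1 is mono-O-ethylated (EtI, K2CO3, acetone; the second hydroxyl stays hydrogen-bonded to the ketone) to give 1-(2-ethoxy-6-hydroxy-4-methoxyphenyl)ethan-1-one F2. C-Prenylation of its phenoxide with 2 (aq. KOH, 0 °C → rt), a classical but unselective reaction, gives 1-[6-ethoxy-2-hydroxy-4-methoxy-3-(3-methylbut-2-enyl)phenyl]ethan-1-one F3, which has to be separated from O-alkylated and para-alkylated material. MOM protection (NaH, MOMCl, DMF) then gives 15. This path gives up the built-in regiocontrol and serves only as a reserve.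

Step 11. Iodide attacks an ethyl carbon more slowly than a methyl carbon, so conversion may stall. On longer heating the Lewis acid may open the benzylic C2–O1 bond (epimerisation at C2), or hydrogen iodide may add to the prenyl double bond. The fallback protects first and then cleaves with a boron halide at low temperature; it sets out from 22 and comes back at target 23. Acetylation (Ac2O, pyridine) gives (2R,3R)-3-acetoxy-2-(3-acetoxy-4-methoxyphenyl)-5-ethoxy-7-methoxy-8-(3-methylbut-2-enyl)-2,3-dihydro-4H-chromen-4-one F4, which has no free hydroxyl that could release HCl. BCl3 (CH2Cl2, −78 → −20 °C) should cleave only the ether chelated to the C4 carbonyl and give (2R,3R)-3-acetoxy-2-(3-acetoxy-4-methoxyphenyl)-5-hydroxy-7-methoxy-8-(3-methylbut-2-enyl)-2,3-dihydro-4H-chromen-4-one F5. Acid-catalysed methanolysis (HCl, MeOH, rt) then removes both acetates without base and gives 23.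

Step 9. The ketone of 19 is twisted out of the plane of ring A by its two ortho substituents and may bind poorly to the peptide, so the uncatalysed background epoxidation may lower the facial selectivity. The fallback uses resolution instead of asymmetric catalysis; it sets out from chalcone 19 and comes back at 22. Weitz–Scheffer epoxidation (H2O2, NaOH, MeOH/THF, 0 °C) gives racemic trans-[6-ethoxy-4-methoxy-2-(methoxymethoxy)-3-(3-methylbut-2-enyl)phenyl]{3-[4-methoxy-3-(methoxymethoxy)phenyl]oxiran-2-yl}methanone F6. Treatment as in step 10 gives racemic trans-5-ethoxy-3-hydroxy-2-(3-hydroxy-4-methoxyphenyl)-7-methoxy-8-(3-methylbut-2-enyl)-2,3-dihydro-4H-chromen-4-one F7. Preparative chromatography on a cellulose tris(3,5-dimethylphenylcarbamate) phase then separates the enantiomers and gives (2R,3R)-22.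

Further compounds
F1 | step 2 | 1-(2,6-dihydroxy-4-methoxyphenyl)ethan-1-one | CC(=O)c1c(O)cc(OC)cc1O
F2 | step 2 | 1-(2-ethoxy-6-hydroxy-4-methoxyphenyl)ethan-1-one | CCOc1cc(OC)cc(O)c1C(C)=O
F3 | step 2 | 1-[6-ethoxy-2-hydroxy-4-methoxy-3-(3-methylbut-2-enyl)phenyl]ethan-1-one | CCOc1cc(OC)c(CC=C(C)C)c(O)c1C(C)=O
F4 | step 11 | (2R,3R)-3-acetoxy-2-(3-acetoxy-4-methoxyphenyl)-5-ethoxy-7-methoxy-8-(3-methylbut-2-enyl)-2,3-dihydro-4H-chromen-4-one | COc1ccc([C@H]2Oc3c(CC=C(C)C)c(OC)cc(OCC)c3C(=O)[C@@H]2OC(C)=O)cc1OC(C)=O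
F5 | step 11 | (2R,3R)-3-acetoxy-2-(3-acetoxy-4-methoxyphenyl)-5-hydroxy-7-methoxy-8-(3-methylbut-2-enyl)-2,3-dihydro-4H-chromen-4-one | COc1ccc([C@H]2Oc3c(CC=C(C)C)c(OC)cc(O)c3C(=O)[C@@H]2OC(C)=O)cc1OC(C)=O
F6 | step 9 | racemic trans-[6-ethoxy-4-methoxy-2-(methoxymethoxy)-3-(3-methylbut-2-enyl)phenyl]{3-[4-methoxy-3-(methoxymethoxy)phenyl]oxiran-2-yl}methanone, (2R,3S) and (2S,3R) in equal parts | CCOc1cc(OC)c(CC=C(C)C)c(OCOC)c1C(=O)[C@@H]2O[C@H]2c3ccc(OC)c(OCOC)c3.CCOc1cc(OC)c(CC=C(C)C)c(OCOC)c1C(=O)[C@H]2O[C@@H]2c3ccc(OC)c(OCOC)c3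
F7 | step 9 | racemic trans-5-ethoxy-3-hydroxy-2-(3-hydroxy-4-methoxyphenyl)-7-methoxy-8-(3-methylbut-2-enyl)-2,3-dihydro-4H-chromen-4-one, (2R,3R) and (2S,3S) in equal parts | COc1ccc([C@H]2Oc3c(CC=C(C)C)c(OC)cc(OCC)c3C(=O)[C@@H]2O)cc1O.COc1ccc([C@@H]2Oc3c(CC=C(C)C)c(OC)cc(OCC)c3C(=O)[C@H]2O)cc1O
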